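**Retrosynthetic overview**
1. Target 26 ⇐ Schenck ene reaction (¹O₂) on the E-Δ13 alkene 25; butenolide of 25 ⇐ γ-hydroxy-ynoate 23 (Zn–ProPhenol alkynylation, then Me₂CuLi/lactonization).
2. E-C13=C14 ⇐ Negishi carboalumination of alkyne 16 and ethylene oxide opening; alkyne ⇐ methyl ketone 13.
3. 6α-OH and C4 ester ⇐ carboxylate-directed γ-C–H lactonization of acid 12, then methanolysis; CO₂H ⇐ phenyl (RuO₄).
4. Decalin (ring A then ring B in one cascade; C4, C5, C8, C9, C10 set) ⇐ chiral IDPi Brønsted-acid bicyclization of achiral trienone 9, ended by the ketone oxygen.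
5. Trienone 9 ⇐ (E)-geranylacetone 1 + 3-phenylbut-3-en-1-ol 5 (SeO₂ oxidation, Cu-catalysed Grignard coupling).

Assumption: the SMILES fixes the absolute configuration as 4R,5R,6S,8R,9R,10S,13R,16S, with decalin carbons C1–C10 (C4 = ester carbon, C9 = side-chain carbon), side chain C11–C19 counted outward from C9 (C16 = lactone CH–O, C19 = lactone C=O), and α = the face opposite the C10 methyl.

**Step 1**
Reactants: 1 (5E)-6,10-dimethylundeca-5,9-dien-2-one ((E)-geranylacetone)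
Product: 2 2-[(3E)-4,8-dimethylnona-3,7-dien-1-yl]-2-methyl-1,3-dioxolane
Conditions: ethylene glycol, PPTS (cat.), benzene, reflux, Dean–Stark
Reagents that add atoms: ethylene glycol, OCCO
Why: Acid-catalysed ketalization masks the ketone against the Grignard reagent of step 5; no stereocentre is formed.

**Step 2**
Reactants: 2 2-[(3E)-4,8-dimethylnona-3,7-dien-1-yl]-2-methyl-1,3-dioxolane
Product: 3 (2E,6E)-2,6-dimethyl-9-(2-methyl-1,3-dioxolan-2-yl)nona-2,6-dien-1-ol
Conditions: SeO2 (0.2 eq), t-BuOOH (3 eq), salicylic acid (cat.), CH2Cl2, rt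
Reagents that add atoms: tert-butyl hydroperoxide, CC(C)(C)OO
Why: Sharpless SeO2/TBHP allylic oxidation (ene then [2,3] shift) hydroxylates the E-methyl of the more reactive terminal trisubstituted alkene, giving the E-allylic alcohol.

**Step 3**
Reactants: 3 (2E,6E)-2,6-dimethyl-9-(2-methyl-1,3-dioxolan-2-yl)nona-2,6-dien-1-ol
Product: 4 2-[(3E,7E)-9-bromo-4,8-dimethylnona-3,7-dien-1-yl]-2-methyl-1,3-dioxolane
Conditions: CBr4, PPh3, CH2Cl2, 0 °C
Reagents that add atoms: tetrabromomethane, BrC(Br)(Br)Br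
Why: Appel bromination converts the primary allylic alcohol to the bromide under neutral conditions with retention of the E geometry.

**Step 4**
Reactants: 5 3-phenylbut-3-en-1-ol
Product: 6 (4-bromobut-1-en-2-yl)benzene
Conditions: CBr4, PPh3, CH2Cl2, 0 °C to rt
Reagents that add atoms: tetrabromomethane, BrC(Br)(Br)Br
Why: Appel bromination of a primary alcohol gives the homoallylic bromide needed for the Grignard reagent.

**Step 5**
Reactants: 6 (4-bromobut-1-en-2-yl)benzene; 4 2-[(3E,7E)-9-bromo-4,8-dimethylnona-3,7-dien-1-yl]-2-methyl-1,3-dioxolane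
Product: 8 2-[(3E,7E)-4,8-dimethyl-12-phenyltrideca-3,7,12-trien-1-yl]-2-methyl-1,3-dioxolane, via Grignard reagent 7 (not isolated)
Conditions: Mg, THF; then 4, Li2CuCl4 (3 mol%), THF, −78 to 0 °C
Reagents that add atoms: none
Why: Kochi Cu-catalysed Grignard coupling with a primary allylic bromide goes by SN2 (α) attack and keeps the E-alkene, joining the α-styryl cap to the terpenoid chain.

**Step 6**
Reactants: 8 2-[(3E,7E)-4,8-dimethyl-12-phenyltrideca-3,7,12-trien-1-yl]-2-methyl-1,3-dioxolane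
Product: 9 (5E,9E)-6,10-dimethyl-14-phenylpentadeca-5,9,14-trien-2-one
Conditions: PPTS (0.2 eq), acetone/H2O, 50 °C
Reagents that add atoms: water, O
Why: Mild acid hydrolysis of the dioxolane frees the ketone, which is the terminating nucleophile of the cyclization, without protonating the alkenes.

**Step 7**
Reactants: 9 (5E,9E)-6,10-dimethyl-14-phenylpentadeca-5,9,14-trien-2-one
Product: 11 (4R,5R,8R,9R,10S)-8α-hydroxy-4β,8β,10β-trimethyl-4α-phenyl-9β-(3-oxobutyl)-trans-decalin, via cyclic enol ether 10 (not isolated)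
Conditions: IDPi (confined imidodiphosphorimidate, 3 mol%; the enantiomer that gives the drawn configuration of 11), PFTB/HFIP, −40 °C; then 1 M HCl, THF, rt
Reagents that add atoms: water, O
Why: Proposed new method: an IDPi-catalysed, proton-initiated cation–olefin bicyclization that starts at an α-alkylstyrene (phenyl as latent carboxyl) and ends on the ketone oxygen; Markovnikov protonation gives a tertiary benzylic cation held in the chiral anion pocket, the E,E-triene folds chair–chair with phenyl equatorial (the syn-phenyl rotamer eclipses C2), anti additions set C4, C5, C10, C9 and 8α-O (Stork–Eschenmoser), and the oxocarbenium ion loses H+ to return the catalyst and give enol ether 10, which is hydrolysed; closest known reactions are the IDPi-catalysed homofarnesol-to-ambrox cyclization and the racemic acid-mediated farnesylacetone-to-sclareol-oxide cyclization.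

**Step 8**
Reactants: 11 (4R,5R,8R,9R,10S)-8α-hydroxy-4β,8β,10β-trimethyl-4α-phenyl-9β-(3-oxobutyl)-trans-decalin
Product: 12 (4R,5R,8R,9R,10S)-8α-hydroxy-4β,8β,10β-trimethyl-9β-(3-oxobutyl)-trans-decalin-4α-carboxylic acid
Conditions: RuCl3·xH2O (5 mol%), NaIO4 (16 eq), CCl4/MeCN/H2O, rt
Reagents that add atoms: sodium periodate, [Na+].[O-]I(=O)(=O)=O
Why: Sharpless RuO4 degradation of the phenyl ring leaves its ipso carbon as CO2H; the quaternary C4, tertiary alcohol and ketone are inert, so configuration is kept.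

**Step 9**
Reactants: 12 (4R,5R,8R,9R,10S)-8α-hydroxy-4β,8β,10β-trimethyl-9β-(3-oxobutyl)-trans-decalin-4α-carboxylic acid
Product: 13 (4R,5R,6S,8R,9R,10S)-8α-hydroxy-4β,8β,10β-trimethyl-9β-(3-oxobutyl)-trans-decalin-4α-carboxylic acid 6α-lactone
Conditions: [Mn(OTf)2(TIPSpdp)] (2 mol%, enantiomer matched to 12), H2O2 (aq., 2.5 eq, slow addition), TFE, 0 °C
Reagents that add atoms: none
Why: Carboxylate-directed Mn-oxo γ-C–H lactonization (1,7-HAT then rebound, White/Costas type); the equatorial 4α-carboxyl reaches only the peri C6 methylene and rebound on the α face gives 6α-O (6S).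

**Step 10**
Reactants: 13 (4R,5R,6S,8R,9R,10S)-8α-hydroxy-4β,8β,10β-trimethyl-9β-(3-oxobutyl)-trans-decalin-4α-carboxylic acid 6α-lactone
Product: 15 (4R,5R,6S,8R,9R,10S)-9β-(but-3-yn-1-yl)-8α-hydroxy-4β,8β,10β-trimethyl-trans-decalin-4α-carboxylic acid 6α-lactone, via enol phosphate 14 (not isolated)
Conditions: LDA (2.2 eq), THF, −78 °C; ClP(O)(OEt)2; then LDA (2.5 eq), −78 °C to rt
Reagents that add atoms: none
Why: Negishi methyl ketone-to-alkyne conversion (kinetic enol phosphate, then elimination); the lactone has no α-hydrogen and LDA is non-nucleophilic, so it survives.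

**Step 11**
Reactants: 15 (4R,5R,6S,8R,9R,10S)-9β-(but-3-yn-1-yl)-8α-hydroxy-4β,8β,10β-trimethyl-trans-decalin-4α-carboxylic acid 6α-lactone
Product: 16 methyl (4R,5R,6S,8R,9R,10S)-9β-(but-3-yn-1-yl)-6α,8α-dihydroxy-4β,8β,10β-trimethyl-trans-decalin-4α-carboxylate
Conditions: NaOMe (0.5 eq), MeOH, 0 °C to rt; AcOH quench
Reagents that add atoms: methanol, CO
Why: Base-catalysed methanolysis (transesterification) opens the strained trans-fused γ-lactone to the methyl ester and free 6α-OH without touching C6.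

**Step 12**
Reactants: 16 methyl (4R,5R,6S,8R,9R,10S)-9β-(but-3-yn-1-yl)-6α,8α-dihydroxy-4β,8β,10β-trimethyl-trans-decalin-4α-carboxylate; 17 ethylene oxide
Product: 20 methyl (4R,5R,6S,8R,9R,10S)-6α,8α-dihydroxy-9β-[(3E)-6-hydroxy-3-methylhex-3-en-1-yl]-4β,8β,10β-trimethyl-trans-decalin-4α-carboxylate, via alkenylalane 18 (not isolated), via lithium alanate 19 (not isolated)
Conditions: Me3Al (5 eq), Cp2ZrCl2 (0.5 eq), CH2Cl2, 0 °C to rt; n-BuLi, −78 °C; then 17, −78 to 0 °C; aq. Rochelle salt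
Reagents that add atoms: trimethylaluminium, C[Al](C)C
Why: Negishi Zr-catalysed syn-carboalumination fixes the E-trisubstituted C13=C14 alkene, and the derived alanate opens ethylene oxide to add C15–C16; the hindered C4 ester tolerates Me3Al.

**Step 13**
Reactants: 20 methyl (4R,5R,6S,8R,9R,10S)-6α,8α-dihydroxy-9β-[(3E)-6-hydroxy-3-methylhex-3-en-1-yl]-4β,8β,10β-trimethyl-trans-decalin-4α-carboxylate
Product: 21 methyl (4R,5R,6S,8R,9R,10S)-6α,8α-dihydroxy-4β,8β,10β-trimethyl-9β-[(3E)-3-methyl-6-oxohex-3-en-1-yl]-trans-decalin-4α-carboxylate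
Conditions: TEMPO (0.1 eq), PhI(OAc)2 (1.2 eq), CH2Cl2, rt; used crude
Reagents that add atoms: none
Why: TEMPO/BAIB oxidation is selective for the primary alcohol over the hindered secondary 6α-OH and the tertiary 8α-OH and is mild enough for the β,γ-unsaturated aldehyde.

**Step 14**
Reactants: 21 methyl (4R,5R,6S,8R,9R,10S)-6α,8α-dihydroxy-4β,8β,10β-trimethyl-9β-[(3E)-3-methyl-6-oxohex-3-en-1-yl]-trans-decalin-4α-carboxylate; 22 methyl propiolate
Product: 23 methyl (4R,5R,6S,8R,9R,10S)-6α,8α-dihydroxy-9β-[(3E,6S)-6-hydroxy-9-methoxy-3-methyl-9-oxonon-3-en-7-yn-1-yl]-4β,8β,10β-trimethyl-trans-decalin-4α-carboxylate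
Conditions: Me2Zn (4 eq), (R,R)-ProPhenol (20 mol%), Ph3PO (40 mol%), toluene, 0 °C; aq. NH4Cl
Reagents that add atoms: none
Why: Trost Zn–ProPhenol asymmetric alkynylation sets C16 (S, Re-face addition) under catalyst control; the (R,R) ligand is assumed to give this sense, to be confirmed by Mosher analysis, with the (S,S) ligand used otherwise.

**Step 15**
Reactants: 23 methyl (4R,5R,6S,8R,9R,10S)-6α,8α-dihydroxy-9β-[(3E,6S)-6-hydroxy-9-methoxy-3-methyl-9-oxonon-3-en-7-yn-1-yl]-4β,8β,10β-trimethyl-trans-decalin-4α-carboxylate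
Product: 25 methyl (4R,5R,6S,8R,9R,10S)-6α,8α-dihydroxy-4β,8β,10β-trimethyl-9β-{(3E)-3-methyl-5-[(2S)-3-methyl-5-oxo-2,5-dihydrofuran-2-yl]pent-3-en-1-yl}-trans-decalin-4α-carboxylate, via hydroxy enoate 24 (not isolated)
Conditions: Me2CuLi (from MeLi and CuI, 5 eq), THF, −78 °C; aq. NH4Cl
Reagents that add atoms: lithium dimethylcuprate, [Li+].C[Cu-]C
Why: Syn-carbocupration of the γ-hydroxy ynoate gives the Z-β-methyl enoate, which lactonizes on work-up to the butenolide; the C16–O bond is not broken, so 16S is kept.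

**Step 16**
Reactants: 25 methyl (4R,5R,6S,8R,9R,10S)-6α,8α-dihydroxy-4β,8β,10β-trimethyl-9β-{(3E)-3-methyl-5-[(2S)-3-methyl-5-oxo-2,5-dihydrofuran-2-yl]pent-3-en-1-yl}-trans-decalin-4α-carboxylate
Product: 26 methyl (4R,5R,6S,8R,9R,10S)-9β-{(3R,4E)-3-hydroperoxy-3-methyl-5-[(2S)-3-methyl-5-oxo-2,5-dihydrofuran-2-yl]pent-4-en-1-yl}-6α,8α-dihydroxy-4β,8β,10β-trimethyl-trans-decalin-4α-carboxylate (CNP0128148.1)
Conditions: O2, tetraphenylporphyrin (1 mol%), CH2Cl2, white LED, −20 °C; preparative HPLC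
Reagents that add atoms: dioxygen, O=O
Why: Schenck ene reaction of singlet oxygen puts O on C13 and removes H from C15 to give the tertiary hydroperoxide and the E-14 alkene (the butenolide alkene is too electron-poor to react); C13 is created here without facial control (about 1:1), so the 13R epimer is separated by HPLC from the 13S epimer and the 14-OOH regioisomers.

**Compound list**
1 | (5E)-6,10-dimethylundeca-5,9-dien-2-one ((E)-geranylacetone) | CC(=O)CC/C=C(\C)CCC=C(C)C | starting material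
2 | 2-[(3E)-4,8-dimethylnona-3,7-dien-1-yl]-2-methyl-1,3-dioxolane | CC1(CC/C=C(\C)CCC=C(C)C)OCCO1 | intermediate
3 | (2E,6E)-2,6-dimethyl-9-(2-methyl-1,3-dioxolan-2-yl)nona-2,6-dien-1-ol | CC1(CC/C=C(\C)CC/C=C(\C)CO)OCCO1 | intermediate
4 | 2-[(3E,7E)-9-bromo-4,8-dimethylnona-3,7-dien-1-yl]-2-methyl-1,3-dioxolane | CC1(CC/C=C(\C)CC/C=C(\C)CBr)OCCO1 | intermediate
5 | 3-phenylbut-3-en-1-ol | C=C(CCO)c1ccccc1 | starting material
6 | (4-bromobut-1-en-2-yl)benzene | C=C(CCBr)c1ccccc1 | intermediate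
7 | (3-phenylbut-3-en-1-yl)magnesium bromide (not isolated) | C=C(CC[Mg]Br)c1ccccc1 | intermediate
8 | 2-[(3E,7E)-4,8-dimethyl-12-phenyltrideca-3,7,12-trien-1-yl]-2-methyl-1,3-dioxolane | CC1(CC/C=C(\C)CC/C=C(\C)CCCC(=C)c2ccccc2)OCCO1 | intermediate
9 | (5E,9E)-6,10-dimethyl-14-phenylpentadeca-5,9,14-trien-2-one | CC(=O)CC/C=C(\C)CC/C=C(\C)CCCC(=C)c1ccccc1 | intermediate
10 | (4R,5R,8R,9R,10S)-8α,13-epoxy-4α-phenyl tricyclic enol ether with C12=C13 (sclareol-oxide type; not isolated) | c3ccccc3[C@]1(C)CCC[C@@]2(C)[C@H]1CC[C@@]4(C)OC(C)=CC[C@H]24 | intermediate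
11 | (4R,5R,8R,9R,10S)-8α-hydroxy-4β,8β,10β-trimethyl-4α-phenyl-9β-(3-oxobutyl)-trans-decalin | c3ccccc3[C@]1(C)CCC[C@@]2(C)[C@H]1CC[C@@](C)(O)[C@@H]2CCC(C)=O | intermediate
12 | (4R,5R,8R,9R,10S)-8α-hydroxy-4β,8β,10β-trimethyl-9β-(3-oxobutyl)-trans-decalin-4α-carboxylic acid | OC(=O)[C@]1(C)CCC[C@@]2(C)[C@H]1CC[C@@](C)(O)[C@@H]2CCC(C)=O | intermediate
13 | 6α-lactone of 12 (γ-lactone C4–C(=O)–O–C6; 4R,5R,6S,8R,9R,10S) | O=C3[C@]1(C)CCC[C@@]2(C)[C@H]1[C@@H](O3)C[C@@](C)(O)[C@@H]2CCC(C)=O | intermediate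
14 | kinetic enol diethyl phosphate of 13 (not isolated) | O=C3[C@]1(C)CCC[C@@]2(C)[C@H]1[C@@H](O3)C[C@@](C)(O)[C@@H]2CCC(=C)OP(=O)(OCC)OCC | intermediate
15 | 9β-(but-3-yn-1-yl) alkyne lactone (4R,5R,6S,8R,9R,10S) | O=C3[C@]1(C)CCC[C@@]2(C)[C@H]1[C@@H](O3)C[C@@](C)(O)[C@@H]2CCC#C | intermediate
16 | methyl (4R,5R,6S,8R,9R,10S)-9β-(but-3-yn-1-yl)-6α,8α-dihydroxy-4β,8β,10β-trimethyl-trans-decalin-4α-carboxylate | COC(=O)[C@]1(C)CCC[C@@]2(C)[C@H]1[C@@H](O)C[C@@](C)(O)[C@@H]2CCC#C | intermediate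
17 | ethylene oxide | C1CO1 | starting material
18 | (E)-alkenyl(dimethyl)alane of 16, both OH as O–AlMe2 (not isolated) | COC(=O)[C@]1(C)CCC[C@@]2(C)[C@H]1[C@@H](O[Al](C)C)C[C@@](C)(O[Al](C)C)[C@@H]2CC/C(C)=C/[Al](C)C | intermediate
19 | lithium butyl(dimethyl)alkenylalanate from 18 (not isolated) | [Li+].COC(=O)[C@]1(C)CCC[C@@]2(C)[C@H]1[C@@H](O[Al](C)C)C[C@@](C)(O[Al](C)C)[C@@H]2CC/C(C)=C/[Al-](C)(C)CCCC | intermediate
20 | methyl (4R,5R,6S,8R,9R,10S)-6α,8α-dihydroxy-9β-[(3E)-6-hydroxy-3-methylhex-3-en-1-yl]-4β,8β,10β-trimethyl-trans-decalin-4α-carboxylate | COC(=O)[C@]1(C)CCC[C@@]2(C)[C@H]1[C@@H](O)C[C@@](C)(O)[C@@H]2CC/C(C)=C/CCO | intermediate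
21 | methyl (4R,5R,6S,8R,9R,10S)-6α,8α-dihydroxy-4β,8β,10β-trimethyl-9β-[(3E)-3-methyl-6-oxohex-3-en-1-yl]-trans-decalin-4α-carboxylate | COC(=O)[C@]1(C)CCC[C@@]2(C)[C@H]1[C@@H](O)C[C@@](C)(O)[C@@H]2CC/C(C)=C/CC=O | intermediate
22 | methyl propiolate | C#CC(=O)OC | starting material
23 | (16S)-γ-hydroxy ynoate: methyl (4R,5R,6S,8R,9R,10S)-6α,8α-dihydroxy-9β-[(3E,6S)-6-hydroxy-9-methoxy-3-methyl-9-oxonon-3-en-7-yn-1-yl]-4β,8β,10β-trimethyl-trans-decalin-4α-carboxylate | COC(=O)[C@]1(C)CCC[C@@]2(C)[C@H]1[C@@H](O)C[C@@](C)(O)[C@@H]2CC/C(C)=C/C[C@H](O)C#CC(=O)OC | intermediate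
24 | (16S,17Z)-γ-hydroxy-β-methyl enoate (not isolated) | COC(=O)[C@]1(C)CCC[C@@]2(C)[C@H]1[C@@H](O)C[C@@](C)(O)[C@@H]2CC/C(C)=C/C[C@H](O)/C(C)=C\C(=O)OC | intermediate
25 | methyl (4R,5R,6S,8R,9R,10S)-6α,8α-dihydroxy-4β,8β,10β-trimethyl-9β-{(3E)-3-methyl-5-[(2S)-3-methyl-5-oxo-2,5-dihydrofuran-2-yl]pent-3-en-1-yl}-trans-decalin-4α-carboxylate | COC(=O)[C@]1(C)CCC[C@@]2(C)[C@H]1[C@@H](O)C[C@@](C)(O)[C@@H]2CC/C(C)=C/C[C@@H]1OC(=O)C=C1C | intermediate
26 | CNP0128148.1, the (13R,14E,16S)-13-hydroperoxide | COC(=O)[C@]1(C)CCC[C@@]2(C)[C@H]1[C@@H](O)C[C@@](C)(O)[C@@H]2CC[C@](C)(/C=C/[C@@H]1OC(=O)C=C1C)OO | target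

**Step count**
Total: 16 steps. Longest linear sequence: 15 (steps 1–3 and 5–16; step 4 makes the side fragment).

**Three steps most likely to fail**

Step 7 (proposed new cyclization). The risks are protonation at an internal alkene, incomplete bicyclization and low ee with a long-lived benzylic cation. The fallback uses known chemistry and sets out from 9. Classical racemic cyclization (SnCl4, CH2Cl2, −78 °C, then aqueous HCl) gives the racemic hydroxy ketone F1. RuCl3/NaIO4 gives the racemic acid F2. This is resolved by crystallizing the 1-phenylethylammonium salt F3, using the amine enantiomer that gives the less soluble salt with 12, and releasing the acid with dilute HCl, which returns to the route at 12.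

Step 9 (directed C–H lactonization). The risks are oxidation at ring-A methylenes and Baeyer–Villiger reaction of the ketone. The fallback sets out from 12 and uses an amidyl-radical 1,5-hydrogen shift in place of the metal-oxo. MeOH/PPTS closes the hydroxy ketone to the cyclic methyl ketal acid F4, which masks the tertiary OH. CDI then NH3 gives the primary amide F5. PhI(OAc)2/I2 under light (Barton N-iodoamide photolysis, Suárez conditions) moves H from C6 to nitrogen, and the C6 iodide closes on the amide oxygen to the iminolactone F6. Aqueous HCl/THF hydrolyses the imine and the ketal and returns to the route at 13.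

Step 16 (ene reaction). The risks are that C13 is not controlled and that 14-hydroperoxide regioisomers form, so the isolated yield may be low. The fallback sets out from 25 and controls C13 by reagent:
- 2,2-Dimethoxypropane/PPTS gives the 6,8-O-isopropylidene acetal F7, which stops the 8α-OH from opening the epoxide.
- Shi epoxidation (fructose-derived ketone of the hand that gives the 13S,14S epoxide, Oxone, buffered) gives the epoxide F8.
- Ethereal H2O2 with catalytic phosphomolybdic acid opens it at tertiary C13 with inversion to the (13R,14S)-13-hydroperoxy-14-ol F9.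
- Et3SiCl/imidazole caps the OOH as the triethylsilyl peroxide F10.
- Martin sulfurane dehydrates the C14 alcohol (only C15 carries β-hydrogens) to the E-14-ene F11.
- HF·pyridine then aqueous AcOH removes the silyl group and the acetonide and returns to the route at 26.

**Further compounds**
F1 | step 7 | racemic 8α-hydroxy-4β,8β,10β-trimethyl-4α-phenyl-9β-(3-oxobutyl)-trans-decalin (rac-11; one enantiomer drawn) | c3ccccc3[C@]1(C)CCC[C@@]2(C)[C@H]1CC[C@@](C)(O)[C@@H]2CCC(C)=O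
F2 | step 7 | racemic 8α-hydroxy-4β,8β,10β-trimethyl-9β-(3-oxobutyl)-trans-decalin-4α-carboxylic acid (rac-12; one enantiomer drawn) | OC(=O)[C@]1(C)CCC[C@@]2(C)[C@H]1CC[C@@](C)(O)[C@@H]2CCC(C)=O
F3 | step 7 | 1-phenylethylammonium salt of acid 12 (configuration of the amine not encoded in the SMILES) | CC([NH3+])c1ccccc1.[O-]C(=O)[C@]1(C)CCC[C@@]2(C)[C@H]1CC[C@@](C)(O)[C@@H]2CCC(C)=O
F4 | step 9 | (4R,5R,8R,9R,10S,13S)-8α,13-epoxy-13-methoxy cyclic methyl ketal of acid 12 | OC(=O)[C@]1(C)CCC[C@@]2(C)[C@H]1CC[C@@]4(C)O[C@](C)(OC)CC[C@H]24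
F5 | step 9 | primary 4α-carboxamide of F4 | NC(=O)[C@]1(C)CCC[C@@]2(C)[C@H]1CC[C@@]4(C)O[C@](C)(OC)CC[C@H]24
F6 | step 9 | 6α-iminolactone (C4–C(=NH)–O–C6) of the cyclic methyl ketal | N=C3[C@]1(C)CCC[C@@]2(C)[C@H]1[C@@H](O3)C[C@@]4(C)O[C@](C)(OC)CC[C@H]24
F7 | step 16 | 6,8-O-isopropylidene acetal of 25 | COC(=O)[C@]1(C)CCC[C@@]2(C)[C@H]1[C@@H]3C[C@@](C)(OC(C)(C)O3)[C@@H]2CC/C(C)=C/C[C@@H]1OC(=O)C=C1C
F8 | step 16 | (13S,14S)-13,14-epoxide of F7 | COC(=O)[C@]1(C)CCC[C@@]2(C)[C@H]1[C@@H]3C[C@@](C)(OC(C)(C)O3)[C@@H]2CC[C@]4(C)O[C@H]4C[C@@H]1OC(=O)C=C1C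
F9 | step 16 | (13R,14S)-13-hydroperoxy-14-hydroxy acetonide | COC(=O)[C@]1(C)CCC[C@@]2(C)[C@H]1[C@@H]3C[C@@](C)(OC(C)(C)O3)[C@@H]2CC[C@](C)([C@@H](O)C[C@@H]1OC(=O)C=C1C)OO
F10 | step 16 | (13R,14S)-14-hydroxy-13-(triethylsilylperoxy) acetonide | COC(=O)[C@]1(C)CCC[C@@]2(C)[C@H]1[C@@H]3C[C@@](C)(OC(C)(C)O3)[C@@H]2CC[C@](C)([C@@H](O)C[C@@H]1OC(=O)C=C1C)OO[Si](CC)(CC)CC
F11 | step 16 | (13R,14E)-13-(triethylsilylperoxy)-14-ene acetonide (protected 26) | COC(=O)[C@]1(C)CCC[C@@]2(C)[C@H]1[C@@H]3C[C@@](C)(OC(C)(C)O3)[C@@H]2CC[C@](C)(/C=C/[C@@H]1OC(=O)C=C1C)OO[Si](CC)(CC)CC
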